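**Plan**

1. The retrosynthesis first opens the O1–C2 bond of the dihydropyranone ring. The precursor is not the usual hydroxychalcone but its redox isomer: a 2-acyl-3,5-dimethoxy-1,4-benzoquinone carrying the saturated C2–C3 chain.
2. The enabling feature is that O1 and the C6 hydroxyl stand para on ring A, so ring A is a masked 1,4-benzoquinone next to the C4 acyl carbon. C2–H is benzylic to the electron-rich 3,4-dimethoxyphenyl ring and γ to the C4 ketone, so the quinone can take up the two hydrogens of C2/C3 internally.
3. The second cut is the C4–C4a bond: Hoesch acylation of symmetrical 2,6-dimethoxyhydroquinone with 3-(3,4-dimethoxyphenyl)propanenitrile. This fixes the 5,6,7-oxygen pattern and leaves the C6 oxygen unmethylated without any protecting group.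
4. Forward: reduction of 2,6-dimethoxy-1,4-benzoquinone, C-acylation (ring A, the C2–C4 chain and the aryl ring are joined), re-oxidation to the acylquinone, then a redox-neutral cycloisomerization that forms the pyranone ring and the free C6 phenol together.
5. The only stereocentre, C2, is set in that last ring closure by a bifunctional cinchona thiourea catalyst (delivery of O1 to the Si face of C2) and sees no later step.

Key step: step 4

Assumption: one pseudoenantiomer of the thiourea, chosen by trial, is taken to deliver O1 to the Si face of C2 (2S series); the configuration would be checked by ECD.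

**Route**

Step 1
Reactants: 1 2,6-dimethoxy-1,4-benzoquinone
Product: 2 2,6-dimethoxybenzene-1,4-diol
Conditions: Na2S2O4, EtOAc/H2O, rt, N2; used at once
Reagents that add atoms: none
Why: Dithionite reduction of a 1,4-benzoquinone to its hydroquinone is a fast two-electron reduction that touches neither methyl ether and creates no stereocentre.

Step 2
Reactants: 2 2,6-dimethoxybenzene-1,4-diol; 3 3-(3,4-dimethoxyphenyl)propanenitrile
Product: 5 1-(2,5-dihydroxy-4,6-dimethoxyphenyl)-3-(3,4-dimethoxyphenyl)propan-1-one, via ketiminium chloride 4 (not isolated)
Conditions: ZnCl2, HCl (g), Et2O, 0 °C → rt; then H2O, 90 °C, N2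
Reagents that add atoms: water, O; hydrogen chloride, Cl (only in the chloride counter-ion of 4, absent from 5)
Why: Hoesch acylation, in which the nitrilium species from 3 attacks the only free ring position of 2 (C3 = C5 by symmetry, ortho to the C4 hydroxyl and ortho/para to the two methoxy groups, a phloroglucinol-type activation) and hydrolysis of ketiminium salt 4 gives the aryl ketone, while the absence of a free acylium ion avoids closure of the dimethoxyphenylpropanoyl unit to an indanone; no stereocentre is formed.

Step 3
Reactants: 5 1-(2,5-dihydroxy-4,6-dimethoxyphenyl)-3-(3,4-dimethoxyphenyl)propan-1-one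
Product: 6 2-[3-(3,4-dimethoxyphenyl)propanoyl]-3,5-dimethoxycyclohexa-2,5-diene-1,4-dione
Conditions: Ag2O, MgSO4, PhMe, 0 °C → rt, dark, Ar; filtration through Celite, filtrate used directly
Reagents that add atoms: none
Why: Silver(I) oxide oxidation of an acylhydroquinone to the acyl-1,4-benzoquinone is a standard heterogeneous two-electron oxidation under anhydrous conditions, so the dimethoxyphenyl ring, the ketone and the methoxy groups should be untouched and the sensitive quinone is obtained by filtration alone; no stereocentre is formed.

Step 4
Reactants: 6 2-[3-(3,4-dimethoxyphenyl)propanoyl]-3,5-dimethoxycyclohexa-2,5-diene-1,4-dione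
Product: 8 (2S)-2-(3,4-dimethoxyphenyl)-6-hydroxy-5,7-dimethoxy-2,3-dihydro-4H-chromen-4-one, via dihydroxychalcone 7 (not isolated)
Conditions: bifunctional 3,5-bis(trifluoromethyl)phenyl thiourea derived from 9-amino-9-deoxy-epi-quinidine or 9-amino-9-deoxy-epi-quinine (10 mol %, used as whichever pseudoenantiomer delivers (2S)-8), 4 Å MS, PhMe, −20 °C; then AcOH quench, SiO2 filtration
Reagents that add atoms: none
Why: Proposed new method: the quinuclidine nitrogen of the catalyst enolizes the C3 methylene of 6, and loss of the benzylic C2–H from this dienol with electron flow through C4=C4a and C5 into the C6 carbonyl (a vinylogous 1,4-elimination with the quinone ring as two-electron acceptor), followed by O-to-O proton shifts, should give the aromatic (E)-2',5'-dihydroxychalcone 7, so the quinone of ring A acts as built-in oxidant for C2 and the hydrogens taken from C2/C3 end on O1 and on the C6 oxygen. The phenol O1 of 7 then adds to C2 in an oxa-Michael reaction that closes the dihydropyranone ring in a 6-endo-trig mode. The closest known reaction types are the amine-promoted tautomerization of alkyl-1,4-benzoquinones to quinone methides and the quinone (DDQ) dehydrogenation of dihydrochalcones for the redox half, and the cinchona thiourea-catalysed asymmetric oxa-Michael cyclization of 2'-hydroxychalcones to flavanones for the ring closure. The C2 stereocentre is under catalyst control: the thiourea N–H bonds bind the C4 carbonyl while the protonated quinuclidine holds the O1 phenoxide and delivers it to the Si face of C2 of the (E)-enone, which gives 2S. The step needs the tautomerization to outrun nucleophilic attack on the quinone, which the non-nucleophilic anhydrous medium and the acidifying electron-poor quinone next to C4 should secure, and it needs a regioselective ring closure that is not reversed, which is secured because only O1 (ortho to the acyl group) can reach C2 while the C6 hydroxyl (meta) cannot, and because the C5 methoxy group twists the open chalcone out of conjugation so that the flavanone is strongly favoured and retro-oxa-Michael racemization should be slow at −20 °C.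

**Compound list**

1 | 2,6-dimethoxy-1,4-benzoquinone | COC1=CC(=O)C=C(OC)C1=O | starting material
2 | 2,6-dimethoxybenzene-1,4-diol | COc1cc(O)cc(OC)c1O | intermediate
3 | 3-(3,4-dimethoxyphenyl)propanenitrile | COc1ccc(CCC#N)cc1OC | starting material
4 | 1-(2,5-dihydroxy-4,6-dimethoxyphenyl)-3-(3,4-dimethoxyphenyl)propan-1-iminium chloride (formed in the flask, not isolated) | COc1ccc(CCC(=[NH2+])c2c(O)cc(OC)c(O)c2OC)cc1OC.[Cl-] | intermediate
5 | 1-(2,5-dihydroxy-4,6-dimethoxyphenyl)-3-(3,4-dimethoxyphenyl)propan-1-one | COc1ccc(CCC(=O)c2c(O)cc(OC)c(O)c2OC)cc1OC | intermediate
6 | 2-[3-(3,4-dimethoxyphenyl)propanoyl]-3,5-dimethoxycyclohexa-2,5-diene-1,4-dione | COc1ccc(CCC(=O)C2=C(OC)C(=O)C(OC)=CC2=O)cc1OC | intermediate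
7 | (2E)-1-(2,5-dihydroxy-4,6-dimethoxyphenyl)-3-(3,4-dimethoxyphenyl)prop-2-en-1-one (formed in the flask, not isolated) | COc1ccc(/C=C/C(=O)c2c(O)cc(OC)c(O)c2OC)cc1OC | intermediate
8 | (2S)-2-(3,4-dimethoxyphenyl)-6-hydroxy-5,7-dimethoxy-2,3-dihydro-4H-chromen-4-one | COc1ccc([C@@H]2CC(=O)c3c(cc(OC)c(O)c3OC)O2)cc1OC | target

**Step count**

Total steps: 4. Longest linear sequence: 4 steps (1 → 2 → 5 → 6 → 8).

**Steps most likely to fail**

1. Step 4 (proposed new method). Three processes could defeat it:
 - the hydrogen shift from C2/C3 to the quinone may be slower than amine addition or electron transfer to the quinone, or than attack on its vinylogous-ester methoxy groups;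
 - facial selectivity in the oxa-Michael addition to an enone without a second activating group may be low;
 - the basic catalyst may reopen the product by retro-oxa-Michael reaction and erode the enantiomeric purity.

 Fallback (known chemistry, no quinone, no asymmetric catalysis): it sets out from 2 and returns at 8. Hoesch reaction of 2 with acetonitrile (ZnCl2, HCl, Et2O) would give 1-(2,5-dihydroxy-4,6-dimethoxyphenyl)ethan-1-iminium chloride F1, and hot water would hydrolyse it to 1-(2,5-dihydroxy-4,6-dimethoxyphenyl)ethan-1-one F2. Claisen–Schmidt condensation of F2 with commercial 3,4-dimethoxybenzaldehyde (KOH, EtOH, rt, argon) would give chalcone 7, now isolated. Heating 7 with NaOAc in EtOH would close it to the racemic flavanone F3. Preparative chiral SFC on a polysaccharide carbamate phase would then deliver 8.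

2. Step 3. The acylquinone may isomerize on the weakly basic oxide surface or on handling, before any chiral catalyst is present, which would feed racemic material into step 4. The methoxy group that lies β to two carbonyls may also be lost to adventitious water.

 Fallback (the chain is dehydrogenated at carbon by an external oxidant, so the quinone is bypassed): it sets out from 5 and returns at 7. Silylation of 5 with TMSOTf/Et3N (CH2Cl2, 0 °C) would give the (Z)-silyl enol ether bis(aryl silyl ether) F4. Saegusa–Ito oxidation of F4 with Pd(OAc)2 in MeCN would give the bis(trimethylsilyl) chalcone F5. Citric acid in MeOH would remove the aryl silyl groups to give 7, which would be cyclized to 8 with the catalyst and conditions of step 4.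

3. Step 2. O-Imidate formation at the unhindered hydroxyl may compete with C-acylation, and the hydroquinone may be air-oxidized during the hot aqueous hydrolysis.

 Fallback (radical acylation at the quinone oxidation level): it sets out from 1 and returns at 5. Photo-Friedel–Crafts acylation of 1 with commercial 3-(3,4-dimethoxyphenyl)propanal (irradiation in benzene) should give 5 directly. The excited quinone abstracts the formyl hydrogen and the acyl/semiquinone radical pair collapses at the only free ring position. This skips steps 1 and 2 and makes no new intermediate.

**Further compounds**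

F1 | step 4 | 1-(2,5-dihydroxy-4,6-dimethoxyphenyl)ethan-1-iminium chloride | CC(=[NH2+])c1c(O)cc(OC)c(O)c1OC.[Cl-]
F2 | step 4 | 1-(2,5-dihydroxy-4,6-dimethoxyphenyl)ethan-1-one | CC(=O)c1c(O)cc(OC)c(O)c1OC
F3 | step 4 | racemic 2-(3,4-dimethoxyphenyl)-6-hydroxy-5,7-dimethoxy-2,3-dihydro-4H-chromen-4-one | COc1ccc(C2CC(=O)c3c(cc(OC)c(O)c3OC)O2)cc1OC
F4 | step 3 | [(1Z)-1-[4,6-dimethoxy-2,5-bis(trimethylsilyloxy)phenyl]-3-(3,4-dimethoxyphenyl)prop-1-en-1-yl]oxy(trimethyl)silane | COc1ccc(C/C=C(\O[Si](C)(C)C)c2c(O[Si](C)(C)C)cc(OC)c(O[Si](C)(C)C)c2OC)cc1OC
F5 | step 3 | (2E)-1-[4,6-dimethoxy-2,5-bis(trimethylsilyloxy)phenyl]-3-(3,4-dimethoxyphenyl)prop-2-en-1-one | COc1ccc(/C=C/C(=O)c2c(O[Si](C)(C)C)cc(OC)c(O[Si](C)(C)C)c2OC)cc1OC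
F0 | step 2 | none | none
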